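All ring locants (O1, C2, C3, C3a, C4 to C7, C7a) refer to the benzofuran skeleton of the target. Ring A is the fused benzene ring, ring B the aryl group on C2, ring C the dihydrofuran. Compound numbers are those of the steps and the compound list.

## Analysis of the target

Target 30 is a phenylcoumaran-type neolignan, a 2,3-dihydrobenzofuran. Ring A carries a methoxy group on C7 and an (E)-propenoic acid on C5, ring C carries a hydroxymethyl group on C3, and ring B, a 4-hydroxy-3,5-dimethoxyphenyl group, sits on C2. The two stereocentres, C2 (S) and C3 (R), are adjacent and trans, so ring B and the hydroxymethyl group lie on opposite faces of ring C. The C2–O1 bond is a benzylic ether para to the ring-B phenol. It can ionise to a para-quinone methide under acid and, once the phenol is free, open under base. The phenol is also oxidisable, and the cinnamic acid rules out late hydrogenolysis. The difficulty is to fix both centres absolutely while ring A receives its substitution pattern, with the side chain on C5 para to O1 but meta to the methoxy group. Two features of the structure decide the plan. First, C3 can no longer epimerise once it is not next to a carbonyl group, so a C2/C3 pair made early in an acyclic aldol reaction stays safe. Second, the methoxy carbon C7 is bonded to C7a, which bears O1 and is joined to C3a. Read backwards, C7a=C3a is the enol ether double bond of a dihydrofuran and C7 is a methoxycarbene carbon attached to it, so ring A can be grown last onto a ring C that already holds both stereocentres.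

## Retrosynthetic reasoning

**30 to 29.** The first cut removes only the two O–Si bonds and leads to the bis-silyl ether 29. The phenol and the primary alcohol must be masked against organolithium, carbene complex and triflation chemistry. Silyl groups are chosen because one mild desilylation frees both without touching the alkene, the acid or the benzylic ether; hydrogenolysis and strong acid would not allow that.

**29 to 26 and 27.** The Cα=Cβ bond of the acrylic acid is cut, giving the C5 aldehyde 26 and malonic acid 27. A condensation with decarboxylation gives the E acid directly, so no ester has to be hydrolysed on a sensitive compound. The aldehyde oxidation level at C5 is exactly what the alkyne partner of the key step delivers.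

**26 to 25, 24 and 22.** These are changes of functional group only. The aldehyde is stored as the diethyl acetal 25, and the C4–H bond of 25 is traced back through the triflate 24 to the C4 phenol 22. The extra oxygen on C4 is the price of the ring construction that follows, because the C4 carbon arrives as a carbonyl ligand. Removing it through the triflate costs two steps. The acetal is kept through the reduction so that the aldehyde appears only when it is needed.

**22 to 19 and 20 (key disconnection).** Ring A is cut at C6–C7, C4–C5 and C3a–C4. It falls apart into the carbene carbon of 19 (C7 with its methoxy group), the two alkene carbons of the dihydrofuran in 19 (C7a and C3a), one carbonyl ligand of 19 (C4) and the two alkyne carbons of 20 (C5 and C6). This cut is preferred to any cut in ring C because it leaves ring C and both stereocentres untouched, and it places every ring-A substituent by mechanism: the methoxy group from the carbene, the acetal next to the carbonyl-derived carbon. The forward reaction must insert the alkyne with the right orientation, insert a carbonyl ligand, close the six-membered ring and leave C3 alone.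

**19 to 15 and 16.** The C7–C7a bond and the O–methyl bond are cut. The vinylic C–H next to the ring oxygen of the dihydrofuran 15 is the most acidic position, so metalation, addition to chromium hexacarbonyl 16 and O-methylation should give 19 in one operation.

**15 to 13 and 10.** The enol ether double bond of 15 comes from dehydration of the lactol 13, and 13 comes from oxidative cleavage of the terminal alkene of 10, whose free benzylic hydroxyl closes onto the new aldehyde. Two of the three allyl carbons of 10 become C3a and C7a; the third is lost. This uses the cheapest possible three-carbon branch.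

**10 to 9 and 8.** The primary silyl ether 10 comes from the diol 9, and 9 from reduction of the imide 8. The hydroxymethyl carbon on C3 is the former acyl carbon, and after the reduction C3 is no longer enolisable.

**8 to 6 and 2.** The C2–C3 bond is cut in an aldol sense, which sets both stereocentres in one auxiliary-controlled step. The syn aldol relationship becomes trans on ring C because ring C is closed through the carbinol oxygen and the allyl branch, not through the acyl carbon.

**6 to 3 and 4; 2 to 1.** The imide 6 is the N-acyl derivative of the oxazolidinone 3 and the acid chloride 4. The aldehyde 2 is silylated syringaldehyde 1.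

## Alternatives that were turned down

**Alternative 1: oxidative ring contraction of a flavanone.**
- Disconnection: C3–C3a, with the C3 substituent at the ester level. The precursor is the chromanone A1, (2S)-2-(4-acetoxy-3,5-dimethoxyphenyl)-6-bromo-8-methoxychroman-4-one, in which ring A is still bonded to the carbonyl carbon.
- Forward key step: a trivalent iodine oxidant in an acidic orthoester medium attacks the enol ether of A1 at C3. Loss of the iodane is assisted by a 1,2-shift of the ring-A carbon from the ketal carbon to C3. This contracts the pyranone to ring C and leaves the old carbonyl carbon as the methyl ester of A2, methyl (2S,3S)-2-(4-acetoxy-3,5-dimethoxyphenyl)-5-bromo-7-methoxy-2,3-dihydrobenzofuran-3-carboxylate. The trans arrangement follows because the ester-bearing carbon can equilibrate.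
- For: short access from a chalcone, cheap reagents, one acetate as the only protecting group, and a C5 bromide ready for a Heck reaction. After A2 only ester reduction, Heck coupling and deprotection remain, perhaps eight steps overall against fourteen.
- Against:
  - The same iodonium intermediate can be discharged by migration of ring B from C2 to C3 (the isoflavone pathway) or by elimination to the flavone. An oxygen-rich ring B such as that of A1 is a good migrating group, so the choice of migrating group is least certain for exactly this substitution.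
  - The single stereocentre of A1 is a benzylic ether β to a ketone and can be lost by reversible opening to the hydroxychalcone in the acidic medium.
  - In A2 the C3 proton is α to the ester and β to the aryloxy leaving group O1, so base-induced opening of ring C threatens both centres during the reduction.
- Comparison: this plan is clearly better in step count and cost and needs no stoichiometric chromium. The chosen route offers in return two stereocentres set by an aldol reaction whose outcome does not depend on the electronics of ring B, and no intermediate in which ring C can open reversibly next to a carbonyl group.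

**Alternative 2: Catellani annulation of an aryl iodide with a cis epoxide.**
- Disconnection: both C3–C3a and O1–C7a. Ring C is assembled from the aryl iodide A3, methyl 4-iodo-3-methoxybenzoate, and the cis epoxide A4, (2R,3S)-3-(tert-butyldimethylsilyloxymethyl)-2-[3,5-dimethoxy-4-(methoxymethoxy)phenyl]oxirane.
- Forward key step: zerovalent palladium inserts into the C–I bond of A3, and a strained bicyclic alkene mediator relays the metal to the ortho C–H position. The palladacycle opens A4 at its non-benzylic carbon with inversion (C3–C3a). The mediator is extruded and the freed benzylic alkoxide is joined to the ipso carbon (O1–C7a). The product is A5, methyl (2S,3R)-3-(tert-butyldimethylsilyloxymethyl)-7-methoxy-2-[3,5-dimethoxy-4-(methoxymethoxy)phenyl]-2,3-dihydrobenzofuran-5-carboxylate. Inversion at one carbon and retention at the other turn the cis epoxide into the trans ring C.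
- For: the most convergent of the four plans. Ring A is a simple benzoate with the C5 carbon in place, both ring-C bonds form in one step, and the step is stereospecific, so relative and absolute configuration follow from A4 alone.
- Against:
  - The palladacycle must attack an internal, disubstituted epoxide at the carbon that is not benzylic, while the benzylic carbon of A4 is strongly activated by the para-alkoxy ring B. Ionisation there, by Lewis-acidic divalent palladium or by iodide, leads to rearrangement to a carbonyl compound, to halohydrins or to loss of the cis geometry.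
  - A4, a Z-derived electron-rich aryl epoxide, is hard to make as one enantiomer and hard to keep.
  - After the key step the ester of A5 must still be taken to the acrylic acid in about three steps, and the acetal-type phenol protection must be removed with acid next to the benzylic ether.
- Comparison: this plan is stronger on convergence and probably five or six steps shorter. The chosen strategy offers a chiral building block, the enol ether 15, that comes from a stable aldol adduct, and a key step whose regiochemistry has a simple steric origin. In this alternative, regiochemistry and substrate stability both sit at the weakest point.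

**Alternative 3: stereoconvergent para-quinone methide closure of ring C.**
- Disconnection: O1–C2. The precursor is the open bisphenol A6, (2R)-2-(5-bromo-2-hydroxy-3-methoxyphenyl)-1-(4-hydroxy-3,5-dimethoxyphenyl)propane-1,3-diol, as either carbinol epimer.
- Forward key step: acid ionises the benzylic carbinol of A6, with both epimers giving the same ring-B para-quinone methide. The ring-A phenol oxygen then adds to C2 to give A7, [(2S,3R)-5-bromo-2-(4-hydroxy-3,5-dimethoxyphenyl)-7-methoxy-2,3-dihydrobenzofuran-3-yl]methanol, with the C2 aryl group settling trans to the C3 substituent.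
- For: only C3 has to be set absolutely, and the carbinol configuration is irrelevant. The end game needs no protecting groups, and a Heck reaction of A7 with an acrylate followed by hydrolysis finishes 30. This is likely the shortest plan.
- Against:
  - The one controlling centre, C3, lies next to the quinone methide carbon and is benzylic to ring A. Loss of its proton gives a conjugated stilbene, a typical decomposition of this skeleton, and any reversible proton loss erodes the enantiomeric purity.
  - The trans preference of the closure is a matter of relative stability and kinetics, not stereospecific.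
  - The stereocentre of A6 has to be made by chemistry of an α-aryl carbonyl compound, which is itself prone to racemisation before reduction.
- Comparison: this alternative is stronger on step economy, on protecting-group economy and on avoiding a stoichiometric metal. The chosen strategy offers stereochemical security in its place: the C2–O1 bond exists before ring A does, its configuration is fixed by the aldol step, and no cation or quinone methide is ever generated next to C3.

Key step: step 9

## Route

Remark: pent-4-enoyl chloride (4) is taken as the commercial activated form of pent-4-enoic acid.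

Step 1
Reactants: 1 syringaldehyde
Product: 2 3,5-dimethoxy-4-(triisopropylsilyloxy)benzaldehyde
Conditions: TIPSCl, imidazole, DMF, rt to 40 °C
Reagents that add atoms: triisopropylsilyl chloride, CC(C)[Si](Cl)(C(C)C)C(C)C
Why: Silylation of a phenol with a silyl chloride and imidazole; the two ortho methoxy groups slow it, hence DMF and gentle warming. The triisopropylsilyl ether should withstand organolithium, hydride, periodate and mild acid and fall to fluoride in the last step.

Step 2
Reactants: 3 (S)-4-benzyl-2-oxazolidinone; 4 pent-4-enoyl chloride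
Product: 6 (S)-4-benzyl-3-(pent-4-enoyl)oxazolidin-2-one, via lithium oxazolidinide 5 (not isolated)
Conditions: n-BuLi, THF, −78 °C; then 4, −78 → 0 °C
Reagents that add atoms: none
Why: N-acylation of the lithiated Evans oxazolidinone with an acid chloride; the stereocentre of 3 is not involved.

Step 3
Reactants: 6 (S)-4-benzyl-3-(pent-4-enoyl)oxazolidin-2-one; 2 3,5-dimethoxy-4-(triisopropylsilyloxy)benzaldehyde
Product: 8 (S)-4-benzyl-3-{(2S)-2-[(S)-[3,5-dimethoxy-4-(triisopropylsilyloxy)phenyl](hydroxy)methyl]pent-4-enoyl}oxazolidin-2-one, via dibutylboron Z-enolate 7 (not isolated)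
Conditions: Bu2BOTf, iPr2NEt, CH2Cl2, −78 → 0 °C; then 2, −78 → 0 °C; pH 7 buffer, MeOH, 30% H2O2, 0 °C
Reagents that add atoms: none
Why: Evans boron aldol reaction: soft enolisation should give only the Z-enolate 7, which reacts through a closed Zimmerman–Traxler chair in which the oxazolidinone carbonyl points away from the enolate oxygen and the benzyl group blocks one face. This sets the future C2 and C3 together as the syn (2S,3S) adduct; the oxidative work-up releases the aldol from boron without retro-aldol cleavage.

Step 4
Reactants: 8 the aldol adduct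
Product: 9 (1S,2R)-2-allyl-1-[3,5-dimethoxy-4-(triisopropylsilyloxy)phenyl]propane-1,3-diol
Conditions: LiBH4, MeOH (1 equiv), THF, 0 °C
Reagents that add atoms: none
Why: Reductive removal of the auxiliary; LiBH4 activated by one equivalent of methanol reduces the exocyclic imide carbonyl selectively and 3 is recovered. From here on the carbon that becomes C3 is no longer enolisable.

Step 5
Reactants: 9 the diol
Product: 10 (1S,2R)-2-(tert-butyldimethylsilyloxymethyl)-1-[3,5-dimethoxy-4-(triisopropylsilyloxy)phenyl]pent-4-en-1-ol
Conditions: TBSCl (1.05 equiv), imidazole, CH2Cl2, 0 °C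
Reagents that add atoms: tert-butyldimethylsilyl chloride, CC(C)(C)[Si](C)(C)Cl
Why: Selective silylation of the primary hydroxyl of a 1,3-diol; the hindered secondary benzylic hydroxyl stays free for the later ring closure.

Step 6
Reactants: 10 the homoallyl-type alcohol
Product: 13 (4R,5S)-4-(tert-butyldimethylsilyloxymethyl)-5-[3,5-dimethoxy-4-(triisopropylsilyloxy)phenyl]tetrahydrofuran-2-ol (both anomers), via pentane-1,4,5-triol 11 (not isolated), via hydroxy aldehyde 12 (not isolated)
Conditions: OsO4 (2 mol %), NaIO4, 2,6-lutidine, dioxane/H2O 3:1, rt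
Reagents that add atoms: osmium tetroxide, O=[Os](=O)(=O)=O (transfers oxygen to the alkene); sodium periodate, [Na+].[O-]I(=O)(=O)=O (terminal oxidant that restores OsO4)
Why: Lemieux–Johnson cleavage of the terminal alkene; the aldehyde 12 is trapped at once by the benzylic hydroxyl as the five-membered lactol. OsO4/NaIO4 is preferred to ozone because the electron-rich ring B would compete for ozone, and 2,6-lutidine buffers the medium.

Step 7
Reactants: 13 the lactol
Product: 15 (2S,3R)-3-(tert-butyldimethylsilyloxymethyl)-2-[3,5-dimethoxy-4-(triisopropylsilyloxy)phenyl]-2,3-dihydrofuran, via anomeric mesylate 14 (not isolated)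
Conditions: MsCl, Et3N, CH2Cl2, −40 → 40 °C; NaHCO3 work-up
Reagents that add atoms: none
Why: Dehydration of a lactol through its anomeric sulfonate, with Et3N removing the neighbouring proton, the usual entry to furanoid glycals. Acid is avoided because the benzylic C–O bond of 13 ionises easily; neither stereocentre is at a reacting carbon.

Step 8
Reactants: 15 the dihydrofuran; 16 chromium hexacarbonyl
Product: 19 pentacarbonyl{methoxy[(4R,5S)-4-(tert-butyldimethylsilyloxymethyl)-5-[3,5-dimethoxy-4-(triisopropylsilyloxy)phenyl]-4,5-dihydrofuran-2-yl]methylidene}chromium, via 5-lithio-2,3-dihydrofuran 17 (not isolated), via lithium acylchromate 18 (not isolated)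
Conditions: t-BuLi, THF, −78 → 0 °C; 16, THF, 0 °C → rt; solvent exchange, Me3OBF4, CH2Cl2, 0 °C
Reagents that add atoms: trimethyloxonium tetrafluoroborate, C[O+](C)C.F[B-](F)(F)F
Why: Fischer carbene synthesis: t-BuLi removes the vinylic proton next to the ring oxygen (the future C7a), the vinyllithium 17 adds to a carbonyl ligand of 16, and the acylmetalate 18 is O-methylated by the hard Meerwein salt. No base is present once 19 exists, so the vinylogously acidified allylic C–H (the future C3) is left alone.

Step 9
Reactants: 19 the carbene complex; 20 3,3-diethoxyprop-1-yne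
Product: 22 (2S,3R)-3-(tert-butyldimethylsilyloxymethyl)-5-(diethoxymethyl)-7-methoxy-2-[3,5-dimethoxy-4-(triisopropylsilyloxy)phenyl]-2,3-dihydrobenzofuran-4-ol, via arene tricarbonylchromium complex 21 (not isolated)
Conditions: 20 (2 equiv), degassed THF, 50 °C, argon; then air, rt; chromatography on Et3N-deactivated silica
Reagents that add atoms: none
Why: Dötz benzannulation: thermal loss of one carbonyl ligand from zerovalent chromium opens a site for 20, the alkyne inserts into the chromium–carbene bond, a carbonyl ligand inserts to give a chromium-bound dienylketene, and this closes between the ketene carbon (C4) and C3a; enolisation gives the phenol as its Cr(CO)3 complex 21, which air demetalates. Ring A is thus closed by a 6π electrocyclisation within a formal [3+2+1] assembly, not by a polar exo or endo attack. The closest known reaction type is the benzannulation of alkenyl and cyclic enol ether (dihydropyranyl, glycal-derived) methoxycarbene chromium complexes with terminal alkynes. No stereocentre is created; C2 and C3 lie outside the reacting π system and are carried through unchanged. The step needs regioselective alkyne insertion, and the steric difference between hydrogen and the diethoxymethyl group secures it: the unsubstituted alkyne carbon bonds to the carbene carbon (C6–C7) and the acetal-bearing carbon to the inserted carbonyl (C4–C5). It also needs carbonyl insertion to win over cyclopentannulation, which alkenyl carbene complexes in an ether solvent favour, and a hydrogen on C3a for the final tautomerisation, which the dihydrofuran provides. Neutral, base-free conditions and amine-deactivated silica protect the ortho-hydroxy acetal and the C3 centre.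

Step 10
Reactants: 22 the C4 phenol
Product: 24 (2S,3R)-3-(tert-butyldimethylsilyloxymethyl)-5-(diethoxymethyl)-7-methoxy-2-[3,5-dimethoxy-4-(triisopropylsilyloxy)phenyl]-2,3-dihydrobenzofuran-4-yl trifluoromethanesulfonate, via sodium phenoxide 23 (not isolated)
Conditions: NaH, THF, 0 °C; then PhNTf2, 0 °C → rt
Reagents that add atoms: N-phenylbis(trifluoromethanesulfonimide), O=S(=O)(N(c1ccccc1)S(=O)(=O)C(F)(F)F)C(F)(F)F
Why: O-sulfonylation of a phenoxide with PhNTf2; pre-forming the sodium phenoxide overcomes the hindrance by the two ortho substituents, and the non-acidic conditions spare the acetal and both silyl ethers.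

Step 11
Reactants: 24 the aryl triflate
Product: 25 tert-butyl{[(2S,3R)-5-(diethoxymethyl)-7-methoxy-2-[3,5-dimethoxy-4-(triisopropylsilyloxy)phenyl]-2,3-dihydrobenzofuran-3-yl]methoxy}dimethylsilane
Conditions: Pd(OAc)2 (5 mol %), dppf (10 mol %), HCO2H, Et3N (excess), DMF, 70 °C
Reagents that add atoms: none
Why: Palladium-catalysed reductive cleavage of an aryl triflate by formate: oxidative addition of zerovalent palladium into the C–O bond, formate exchange, decarboxylation to an aryl palladium hydride and reductive elimination of the C4–H bond. The bidentate dppf ligand suits the hindered, electron-rich triflate, and the excess of Et3N keeps the acetal intact.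

Step 12
Reactants: 25 the diethyl acetal
Product: 26 (2S,3R)-3-(tert-butyldimethylsilyloxymethyl)-7-methoxy-2-[3,5-dimethoxy-4-(triisopropylsilyloxy)phenyl]-2,3-dihydrobenzofuran-5-carbaldehyde
Conditions: PPTS (10 mol %), acetone/H2O 10:1, rt
Reagents that add atoms: water, O
Why: Acid-catalysed hydrolysis of an aryl diethyl acetal, which under PPTS should be much faster than cleavage of the primary silyl ether or ionisation of the benzylic ether.

Step 13
Reactants: 26 the C5 aldehyde; 27 malonic acid
Product: 29 (E)-3-[(2S,3R)-3-(tert-butyldimethylsilyloxymethyl)-7-methoxy-2-[3,5-dimethoxy-4-(triisopropylsilyloxy)phenyl]-2,3-dihydrobenzofuran-5-yl]prop-2-enoic acid, via arylidenemalonic acid 28 (not isolated)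
Conditions: 27 (3 equiv), pyridine, piperidine (cat.), 90 °C
Reagents that add atoms: none
Why: Knoevenagel–Doebner condensation: the piperidine-derived iminium condenses with malonic acid to 28, which loses CO2 in hot pyridine to give the E acid. Partial loss of a silyl group here would be harmless, since both are removed in the next step.

Step 14
Reactants: 29 the bis-silyl ether
Product: 30 (E)-3-[(2S,3R)-2-(4-hydroxy-3,5-dimethoxyphenyl)-3-(hydroxymethyl)-7-methoxy-2,3-dihydrobenzofuran-5-yl]prop-2-enoic acid
Conditions: TBAF (4 equiv), AcOH (2 equiv), THF, 0 °C → rt; dilute aqueous HCl work-up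
Reagents that add atoms: none
Why: Fluoride cleavage of both silyl ethers; acetic acid buffers the phenoxide so that ring C is not opened through a quinone methide, and the alkene, the acid and both stereocentres are untouched.

## Compound list

1 | syringaldehyde | COc1cc(C=O)cc(OC)c1O | starting material
2 | 3,5-dimethoxy-4-(triisopropylsilyloxy)benzaldehyde | COc1cc(C=O)cc(OC)c1O[Si](C(C)C)(C(C)C)C(C)C | intermediate
3 | (S)-4-benzyl-2-oxazolidinone | O=C1N[C@@H](Cc2ccccc2)CO1 | starting material
4 | pent-4-enoyl chloride | C=CCCC(=O)Cl | starting material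
5 | lithium (S)-4-benzyl-2-oxo-oxazolidin-3-ide (not isolated) | [Li+].O=C1[N-][C@@H](Cc2ccccc2)CO1 | intermediate
6 | (S)-4-benzyl-3-(pent-4-enoyl)oxazolidin-2-one | C=CCCC(=O)N1[C@@H](Cc2ccccc2)COC1=O | intermediate
7 | dibutylboron Z-enolate of 6 (not isolated) | CCCCB(CCCC)O/C(=C\CC=C)N1[C@@H](Cc2ccccc2)COC1=O | intermediate
8 | (S)-4-benzyl-3-{(2S)-2-[(S)-[3,5-dimethoxy-4-(triisopropylsilyloxy)phenyl](hydroxy)methyl]pent-4-enoyl}oxazolidin-2-one | C=CC[C@H](C(=O)N1[C@@H](Cc2ccccc2)COC1=O)[C@@H](c1cc(OC)c(O[Si](C(C)C)(C(C)C)C(C)C)c(OC)c1)O | intermediate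
9 | (1S,2R)-2-allyl-1-[3,5-dimethoxy-4-(triisopropylsilyloxy)phenyl]propane-1,3-diol | C=CC[C@H](CO)[C@@H](c1cc(OC)c(O[Si](C(C)C)(C(C)C)C(C)C)c(OC)c1)O | intermediate
10 | (1S,2R)-2-(tert-butyldimethylsilyloxymethyl)-1-[3,5-dimethoxy-4-(triisopropylsilyloxy)phenyl]pent-4-en-1-ol | C=CC[C@H](CO[Si](C)(C)C(C)(C)C)[C@@H](c1cc(OC)c(O[Si](C(C)C)(C(C)C)C(C)C)c(OC)c1)O | intermediate
11 | (1S,2R)-2-(tert-butyldimethylsilyloxymethyl)-1-[3,5-dimethoxy-4-(triisopropylsilyloxy)phenyl]pentane-1,4,5-triol, both C4 epimers (not isolated) | OCC(O)C[C@H](CO[Si](C)(C)C(C)(C)C)[C@@H](c1cc(OC)c(O[Si](C(C)C)(C(C)C)C(C)C)c(OC)c1)O | intermediate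
12 | (3R,4S)-3-(tert-butyldimethylsilyloxymethyl)-4-hydroxy-4-[3,5-dimethoxy-4-(triisopropylsilyloxy)phenyl]butanal (not isolated) | O=CC[C@H](CO[Si](C)(C)C(C)(C)C)[C@@H](c1cc(OC)c(O[Si](C(C)C)(C(C)C)C(C)C)c(OC)c1)O | intermediate
13 | (4R,5S)-4-(tert-butyldimethylsilyloxymethyl)-5-[3,5-dimethoxy-4-(triisopropylsilyloxy)phenyl]tetrahydrofuran-2-ol, both anomers | OC1C[C@H](CO[Si](C)(C)C(C)(C)C)[C@@H](c2cc(OC)c(O[Si](C(C)C)(C(C)C)C(C)C)c(OC)c2)O1 | intermediate
14 | (4R,5S)-4-(tert-butyldimethylsilyloxymethyl)-5-[3,5-dimethoxy-4-(triisopropylsilyloxy)phenyl]tetrahydrofuran-2-yl methanesulfonate (not isolated) | CS(=O)(=O)OC1C[C@H](CO[Si](C)(C)C(C)(C)C)[C@@H](c2cc(OC)c(O[Si](C(C)C)(C(C)C)C(C)C)c(OC)c2)O1 | intermediate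
15 | (2S,3R)-3-(tert-butyldimethylsilyloxymethyl)-2-[3,5-dimethoxy-4-(triisopropylsilyloxy)phenyl]-2,3-dihydrofuran | C1=C[C@H](CO[Si](C)(C)C(C)(C)C)[C@@H](c2cc(OC)c(O[Si](C(C)C)(C(C)C)C(C)C)c(OC)c2)O1 | intermediate
16 | chromium hexacarbonyl | O=C=[Cr](=C=O)(=C=O)(=C=O)(=C=O)=C=O | starting material
17 | (2S,3R)-3-(tert-butyldimethylsilyloxymethyl)-2-[3,5-dimethoxy-4-(triisopropylsilyloxy)phenyl]-5-lithio-2,3-dihydrofuran (not isolated) | [Li]C1=C[C@H](CO[Si](C)(C)C(C)(C)C)[C@@H](c2cc(OC)c(O[Si](C(C)C)(C(C)C)C(C)C)c(OC)c2)O1 | intermediate
18 | lithium pentacarbonyl{[(4R,5S)-4-(tert-butyldimethylsilyloxymethyl)-5-[3,5-dimethoxy-4-(triisopropylsilyloxy)phenyl]-4,5-dihydrofuran-2-yl](oxido)methylidene}chromate (not isolated) | [Li+].[O-]C(=[Cr](=C=O)(=C=O)(=C=O)(=C=O)=C=O)C1=C[C@H](CO[Si](C)(C)C(C)(C)C)[C@@H](c2cc(OC)c(O[Si](C(C)C)(C(C)C)C(C)C)c(OC)c2)O1 | intermediate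
19 | pentacarbonyl{methoxy[(4R,5S)-4-(tert-butyldimethylsilyloxymethyl)-5-[3,5-dimethoxy-4-(triisopropylsilyloxy)phenyl]-4,5-dihydrofuran-2-yl]methylidene}chromium | COC(=[Cr](=C=O)(=C=O)(=C=O)(=C=O)=C=O)C1=C[C@H](CO[Si](C)(C)C(C)(C)C)[C@@H](c2cc(OC)c(O[Si](C(C)C)(C(C)C)C(C)C)c(OC)c2)O1 | intermediate
20 | 3,3-diethoxyprop-1-yne | C#CC(OCC)OCC | starting material
21 | tricarbonylchromium η6 complex of 22 on ring A, metal fragment written apart (not isolated) | COc1cc([C@H]2Oc3c(OC)cc(C(OCC)OCC)c(O)c3[C@@H]2CO[Si](C)(C)C(C)(C)C)cc(OC)c1O[Si](C(C)C)(C(C)C)C(C)C.O=C=[Cr](=C=O)=C=O | intermediate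
22 | (2S,3R)-3-(tert-butyldimethylsilyloxymethyl)-5-(diethoxymethyl)-7-methoxy-2-[3,5-dimethoxy-4-(triisopropylsilyloxy)phenyl]-2,3-dihydrobenzofuran-4-ol | COc1cc([C@H]2Oc3c(OC)cc(C(OCC)OCC)c(O)c3[C@@H]2CO[Si](C)(C)C(C)(C)C)cc(OC)c1O[Si](C(C)C)(C(C)C)C(C)C | intermediate
23 | sodium phenoxide of 22 (not isolated) | COc1cc([C@H]2Oc3c(OC)cc(C(OCC)OCC)c([O-])c3[C@@H]2CO[Si](C)(C)C(C)(C)C)cc(OC)c1O[Si](C(C)C)(C(C)C)C(C)C.[Na+] | intermediate
24 | (2S,3R)-3-(tert-butyldimethylsilyloxymethyl)-5-(diethoxymethyl)-7-methoxy-2-[3,5-dimethoxy-4-(triisopropylsilyloxy)phenyl]-2,3-dihydrobenzofuran-4-yl trifluoromethanesulfonate | COc1cc([C@H]2Oc3c(OC)cc(C(OCC)OCC)c(OS(=O)(=O)C(F)(F)F)c3[C@@H]2CO[Si](C)(C)C(C)(C)C)cc(OC)c1O[Si](C(C)C)(C(C)C)C(C)C | intermediate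
25 | tert-butyl{[(2S,3R)-5-(diethoxymethyl)-7-methoxy-2-[3,5-dimethoxy-4-(triisopropylsilyloxy)phenyl]-2,3-dihydrobenzofuran-3-yl]methoxy}dimethylsilane | COc1cc([C@H]2Oc3c(OC)cc(C(OCC)OCC)cc3[C@@H]2CO[Si](C)(C)C(C)(C)C)cc(OC)c1O[Si](C(C)C)(C(C)C)C(C)C | intermediate
26 | (2S,3R)-3-(tert-butyldimethylsilyloxymethyl)-7-methoxy-2-[3,5-dimethoxy-4-(triisopropylsilyloxy)phenyl]-2,3-dihydrobenzofuran-5-carbaldehyde | COc1cc([C@H]2Oc3c(OC)cc(C=O)cc3[C@@H]2CO[Si](C)(C)C(C)(C)C)cc(OC)c1O[Si](C(C)C)(C(C)C)C(C)C | intermediate
27 | malonic acid | O=C(O)CC(=O)O | starting material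
28 | 2-{[(2S,3R)-3-(tert-butyldimethylsilyloxymethyl)-7-methoxy-2-[3,5-dimethoxy-4-(triisopropylsilyloxy)phenyl]-2,3-dihydrobenzofuran-5-yl]methylidene}propanedioic acid (not isolated) | COc1cc([C@H]2Oc3c(OC)cc(C=C(C(=O)O)C(=O)O)cc3[C@@H]2CO[Si](C)(C)C(C)(C)C)cc(OC)c1O[Si](C(C)C)(C(C)C)C(C)C | intermediate
29 | (E)-3-[(2S,3R)-3-(tert-butyldimethylsilyloxymethyl)-7-methoxy-2-[3,5-dimethoxy-4-(triisopropylsilyloxy)phenyl]-2,3-dihydrobenzofuran-5-yl]prop-2-enoic acid | COc1cc([C@H]2Oc3c(OC)cc(/C=C/C(=O)O)cc3[C@@H]2CO[Si](C)(C)C(C)(C)C)cc(OC)c1O[Si](C(C)C)(C(C)C)C(C)C | intermediate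
30 | (E)-3-[(2S,3R)-2-(4-hydroxy-3,5-dimethoxyphenyl)-3-(hydroxymethyl)-7-methoxy-2,3-dihydrobenzofuran-5-yl]prop-2-enoic acid | COc1cc([C@H]2Oc3c(OC)cc(/C=C/C(=O)O)cc3[C@@H]2CO)cc(OC)c1O | target

## Step count and least certain steps

Total step count: 14. Longest linear sequence: 13 steps (steps 1 and 3 to 14 from syringaldehyde 1; steps 2 to 14 from 3 are equally long).

**Step 9 (key step).**
- What may go wrong:
  - The vinylcarbene and dienylketene intermediates may collapse without carbonyl insertion or after a second alkyne insertion.
  - Regiocontrol of the alkyne insertion may erode.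
  - Ethanol may be lost from the ortho-hydroxy acetal in the chromium-bound phenol or on silica.
  - C3 may partly epimerise through the vinylogous acidity of 19 if traces of base are present.
- Fallback: this sets out from 19 and comes back at 26. The C5 carbon is brought in at the alcohol level on a non-ionisable group, which changes the oxidation-state plan and not only the conditions.
  - Compound 19 is benzannulated in the same way with triethyl(prop-2-ynyloxy)silane (C#CCO[Si](CC)(CC)CC). This should give (2S,3R)-3-(tert-butyldimethylsilyloxymethyl)-7-methoxy-5-(triethylsilyloxymethyl)-2-[3,5-dimethoxy-4-(triisopropylsilyloxy)phenyl]-2,3-dihydrobenzofuran-4-ol F1.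
  - Triflation (NaH, PhNTf2) gives the corresponding C4 trifluoromethanesulfonate F2.
  - Reduction with Pd(OAc)2, dppf and formate gives the C4-unsubstituted 5-(triethylsilyloxymethyl) compound F3.
  - Swern conditions (oxalyl chloride, DMSO, Et3N) oxidise the primary benzylic triethylsilyl ether of F3 directly to the aldehyde 26, in the presence of the tert-butyldimethylsilyl ether.

**Step 8.**
- What may go wrong:
  - Deprotonation may compete at the benzylic, oxygen-bearing C–H (the future C2) or ortho to a methoxy group of ring B.
  - O-methylation of the acylmetalate may be incomplete.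
  - The carbene complex may degrade oxidatively during isolation.
- Fallback: this sets out from the lactol 13 and comes back at 19. It generates the same vinyllithium by tin–lithium exchange at low temperature, where no C–H site can compete.
  - Oxidation of 13 (TEMPO, PhI(OAc)2) gives (4R,5S)-4-(tert-butyldimethylsilyloxymethyl)-5-[3,5-dimethoxy-4-(triisopropylsilyloxy)phenyl]dihydrofuran-2(3H)-one F4.
  - Enolisation and phosphorylation (KN(SiMe3)2, (PhO)2P(O)Cl, THF, −78 °C) give the ketene acetal (4R,5S)-4-(tert-butyldimethylsilyloxymethyl)-5-[3,5-dimethoxy-4-(triisopropylsilyloxy)phenyl]-4,5-dihydrofuran-2-yl diphenyl phosphate F5.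
  - Palladium-catalysed stannylation (Me3SnSnMe3, Pd(PPh3)4, LiCl, THF, reflux) gives trimethyl[(4R,5S)-4-(tert-butyldimethylsilyloxymethyl)-5-[3,5-dimethoxy-4-(triisopropylsilyloxy)phenyl]-4,5-dihydrofuran-2-yl]stannane F6.
  - MeLi at −78 °C converts F6 into the vinyllithium 17, which is treated with 16 and Me3OBF4 as in step 8 to give 19.

**Step 7.**
- What may go wrong:
  - The anomeric mesylate may be replaced by chloride without elimination.
  - The lactol may condense with itself to a bis-acetal.
  - The acid-sensitive enol ether may hydrate or oligomerise during work-up.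
- Fallback: this sets out from 13 and comes back at 15. It replaces the base-induced elimination by a thermal syn-elimination.
  - Compound 13 is converted with (PhS)2 and Bu3P into (2S,3R)-3-(tert-butyldimethylsilyloxymethyl)-2-[3,5-dimethoxy-4-(triisopropylsilyloxy)phenyl]-5-(phenylsulfanyl)tetrahydrofuran F7.
  - Oxidation with mCPBA at −78 °C gives the corresponding 5-(phenylsulfinyl)tetrahydrofuran F8.
  - Heating F8 in toluene at 110 °C with Et3N should expel benzenesulfenic acid. Only the ring CH2 carries a β-hydrogen, so the double bond can form only in the enol ether position of 15.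

**Step 11.**
- What may go wrong:
  - Oxidative addition into the electron-rich, doubly ortho-substituted triflate may be slow.
  - S–O cleavage may compete and return the phenol 22.
  - The acetal may be lost if the medium turns acidic.
- Fallback: this sets out from 22 and comes back at 26. It changes the order so that the triflate is activated and less hindered.
  - Hydrolysis of 22 (PPTS, wet acetone) gives (2S,3R)-3-(tert-butyldimethylsilyloxymethyl)-4-hydroxy-7-methoxy-2-[3,5-dimethoxy-4-(triisopropylsilyloxy)phenyl]-2,3-dihydrobenzofuran-5-carbaldehyde F9.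
  - Triflation (NaH, PhNTf2) gives the corresponding 5-formyl C4 trifluoromethanesulfonate F10.
  - The ortho formyl group of F10 is small and electron-withdrawing, so zerovalent palladium should insert more readily. Reduction with Pd(OAc)2, dppf, HCO2H and Et3N gives the aldehyde 26 directly.

## Further compounds

F1 | step 9 | (2S,3R)-3-(tert-butyldimethylsilyloxymethyl)-7-methoxy-5-(triethylsilyloxymethyl)-2-[3,5-dimethoxy-4-(triisopropylsilyloxy)phenyl]-2,3-dihydrobenzofuran-4-ol | COc1cc([C@H]2Oc3c(OC)cc(CO[Si](CC)(CC)CC)c(O)c3[C@@H]2CO[Si](C)(C)C(C)(C)C)cc(OC)c1O[Si](C(C)C)(C(C)C)C(C)C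
F2 | step 9 | (2S,3R)-3-(tert-butyldimethylsilyloxymethyl)-7-methoxy-5-(triethylsilyloxymethyl)-2-[3,5-dimethoxy-4-(triisopropylsilyloxy)phenyl]-2,3-dihydrobenzofuran-4-yl trifluoromethanesulfonate | COc1cc([C@H]2Oc3c(OC)cc(CO[Si](CC)(CC)CC)c(OS(=O)(=O)C(F)(F)F)c3[C@@H]2CO[Si](C)(C)C(C)(C)C)cc(OC)c1O[Si](C(C)C)(C(C)C)C(C)C
F3 | step 9 | tert-butyl{[(2S,3R)-7-methoxy-5-(triethylsilyloxymethyl)-2-[3,5-dimethoxy-4-(triisopropylsilyloxy)phenyl]-2,3-dihydrobenzofuran-3-yl]methoxy}dimethylsilane | COc1cc([C@H]2Oc3c(OC)cc(CO[Si](CC)(CC)CC)cc3[C@@H]2CO[Si](C)(C)C(C)(C)C)cc(OC)c1O[Si](C(C)C)(C(C)C)C(C)C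
F4 | step 8 | (4R,5S)-4-(tert-butyldimethylsilyloxymethyl)-5-[3,5-dimethoxy-4-(triisopropylsilyloxy)phenyl]dihydrofuran-2(3H)-one | O=C1C[C@H](CO[Si](C)(C)C(C)(C)C)[C@@H](c2cc(OC)c(O[Si](C(C)C)(C(C)C)C(C)C)c(OC)c2)O1
F5 | step 8 | (4R,5S)-4-(tert-butyldimethylsilyloxymethyl)-5-[3,5-dimethoxy-4-(triisopropylsilyloxy)phenyl]-4,5-dihydrofuran-2-yl diphenyl phosphate | O=P(Oc1ccccc1)(Oc1ccccc1)OC1=C[C@H](CO[Si](C)(C)C(C)(C)C)[C@@H](c2cc(OC)c(O[Si](C(C)C)(C(C)C)C(C)C)c(OC)c2)O1
F6 | step 8 | trimethyl[(4R,5S)-4-(tert-butyldimethylsilyloxymethyl)-5-[3,5-dimethoxy-4-(triisopropylsilyloxy)phenyl]-4,5-dihydrofuran-2-yl]stannane | C[Sn](C)(C)C1=C[C@H](CO[Si](C)(C)C(C)(C)C)[C@@H](c2cc(OC)c(O[Si](C(C)C)(C(C)C)C(C)C)c(OC)c2)O1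
F7 | step 7 | (2S,3R)-3-(tert-butyldimethylsilyloxymethyl)-2-[3,5-dimethoxy-4-(triisopropylsilyloxy)phenyl]-5-(phenylsulfanyl)tetrahydrofuran, both C5 epimers | c1ccccc1SC1C[C@H](CO[Si](C)(C)C(C)(C)C)[C@@H](c2cc(OC)c(O[Si](C(C)C)(C(C)C)C(C)C)c(OC)c2)O1
F8 | step 7 | (2S,3R)-3-(tert-butyldimethylsilyloxymethyl)-2-[3,5-dimethoxy-4-(triisopropylsilyloxy)phenyl]-5-(phenylsulfinyl)tetrahydrofuran, mixture of isomers at C5 and sulfur | O=S(c1ccccc1)C1C[C@H](CO[Si](C)(C)C(C)(C)C)[C@@H](c2cc(OC)c(O[Si](C(C)C)(C(C)C)C(C)C)c(OC)c2)O1
F9 | step 11 | (2S,3R)-3-(tert-butyldimethylsilyloxymethyl)-4-hydroxy-7-methoxy-2-[3,5-dimethoxy-4-(triisopropylsilyloxy)phenyl]-2,3-dihydrobenzofuran-5-carbaldehyde | COc1cc([C@H]2Oc3c(OC)cc(C=O)c(O)c3[C@@H]2CO[Si](C)(C)C(C)(C)C)cc(OC)c1O[Si](C(C)C)(C(C)C)C(C)C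
F10 | step 11 | (2S,3R)-3-(tert-butyldimethylsilyloxymethyl)-5-formyl-7-methoxy-2-[3,5-dimethoxy-4-(triisopropylsilyloxy)phenyl]-2,3-dihydrobenzofuran-4-yl trifluoromethanesulfonate | COc1cc([C@H]2Oc3c(OC)cc(C=O)c(OS(=O)(=O)C(F)(F)F)c3[C@@H]2CO[Si](C)(C)C(C)(C)C)cc(OC)c1O[Si](C(C)C)(C(C)C)C(C)C
A1 | alternative 1 | (2S)-2-(4-acetoxy-3,5-dimethoxyphenyl)-6-bromo-8-methoxychroman-4-one | COc1cc([C@@H]2CC(=O)c3cc(Br)cc(OC)c3O2)cc(OC)c1OC(C)=O
A2 | alternative 1 | methyl (2S,3S)-2-(4-acetoxy-3,5-dimethoxyphenyl)-5-bromo-7-methoxy-2,3-dihydrobenzofuran-3-carboxylate | COc1cc([C@H]2Oc3c(OC)cc(Br)cc3[C@@H]2C(=O)OC)cc(OC)c1OC(C)=O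
A3 | alternative 2 | methyl 4-iodo-3-methoxybenzoate | COC(=O)c1ccc(I)c(OC)c1
A4 | alternative 2 | (2R,3S)-3-(tert-butyldimethylsilyloxymethyl)-2-[3,5-dimethoxy-4-(methoxymethoxy)phenyl]oxirane (cis) | COCOc1c(OC)cc([C@@H]2[C@H](CO[Si](C)(C)C(C)(C)C)O2)cc1OC
A5 | alternative 2 | methyl (2S,3R)-3-(tert-butyldimethylsilyloxymethyl)-7-methoxy-2-[3,5-dimethoxy-4-(methoxymethoxy)phenyl]-2,3-dihydrobenzofuran-5-carboxylate | COCOc1c(OC)cc([C@H]2Oc3c(OC)cc(C(=O)OC)cc3[C@@H]2CO[Si](C)(C)C(C)(C)C)cc1OC
A6 | alternative 3 | (2R)-2-(5-bromo-2-hydroxy-3-methoxyphenyl)-1-(4-hydroxy-3,5-dimethoxyphenyl)propane-1,3-diol, either C1 epimer | COc1cc(C(O)[C@@H](CO)c2cc(Br)cc(OC)c2O)cc(OC)c1O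
A7 | alternative 3 | [(2S,3R)-5-bromo-2-(4-hydroxy-3,5-dimethoxyphenyl)-7-methoxy-2,3-dihydrobenzofuran-3-yl]methanol | COc1cc([C@H]2Oc3c(OC)cc(Br)cc3[C@@H]2CO)cc(OC)c1O
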